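**Plan**

1. Retrosynthesis: after removal of two silyl ethers, the ten-membered carbocycle is cut at C2–C3 and C3–C4 together, C3 leaving as CO. This is possible because the ring ketone C3 lies between the two ring alkenes C1=C2 and C4=C5 (a cross-conjugated divinyl ketone), so the seco-compound is an E-alkenylstannane (C2) plus a Z-alkenyl iodide (C4), each traceable to an alkyne.
2. Further cuts: the C8–O ester bond (Mitsunobu, inversion), the C7–C8 bond (Barbier allylation of a 3-bromomethylbutenolide, which also unveils the C11=C13 exo-methylene) and the butenolide C7=C11 bond (ring-closing metathesis).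
3. Forward: the lactone ring is made first (steps 1–4) and the C8–C10/C1–C2 fragment separately (steps 5–9); the chain is joined at C7–C8 (step 10) and esterified (step 11); the ten-membered ring is closed last with CO as third component (step 12); desilylation ends the route (step 13).
4. Stereochemistry: C6 from a catalytic enantioselective alkynylation of crotonaldehyde; C10 from a catalytic enantioselective allylboration of an ynone; C7 and C8 from the Barbier step under control of C6, C8 then being inverted in the Mitsunobu step; the side-chain centre from (R)-2-methylbutanoic acid.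
5. Alkene geometry: 4Z from hydroxyl-directed trans-hydroalumination/iodination, 1E from syn-hydrostannylation; both are carried through the coupling with retention.

Key step: step 12

Remark on locants: germacranolide numbering is used. C1=C2 is the E-alkene next to the carbinol C10 (C14 = its methyl), C3 the ring ketone, C4=C5 the Z-alkene (C15 = CH2OH on C4), C6 the lactone O–CH, C7 the ring-fusion CH, C8 the ester CH, C9 the CH2, C11=C13 the exo-methylene, C12 the lactone carbonyl.

Assumption: in the two catalytic enantioselective additions (steps 1 and 5) the ligand antipode written is the one expected by analogy with simple enals and aryl methyl ketones to give the drawn configuration; if the sense of induction proves opposite, the other antipode is used and nothing else changes.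

**Route**

Step 1
Reactants: 1 (E)-but-2-enal; 2 tert-butyldimethyl(prop-2-yn-1-yloxy)silane
Product: 4 (4S,5E)-1-[(tert-butyldimethylsilyl)oxy]hept-5-en-2-yn-4-ol, via methylzinc alkynylide 3 (not isolated)
Conditions: Me2Zn, (R,R)-ProPhenol (10 mol %), Ph3P=O (20 mol %), toluene, 0 °C
Reagents that add atoms: dimethylzinc, C[Zn]C (retained only in intermediate 3)
Why: Zinc–ProPhenol-catalysed enantioselective alkynylation of an enal: the alkynylzinc formed from 2 should add 1,2 to the aldehyde inside the chiral dinuclear zinc pocket, which selects the carbonyl face and so sets C6.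

Step 2
Reactants: 4 (4S,5E)-1-[(tert-butyldimethylsilyl)oxy]hept-5-en-2-yn-4-ol
Product: 6 (2Z,4S,5E)-1-[(tert-butyldimethylsilyl)oxy]-2-iodohepta-2,5-dien-4-ol, via cyclic alkenylaluminate 5 (not isolated)
Conditions: Red-Al, THF, 0 °C; then I2, THF, −78 → 0 °C
Reagents that add atoms: iodine, II; Red-Al, [Na+].COCCO[AlH2-]OCCOC (retained only in intermediate 5)
Why: Hydroxyl-directed trans-hydroalumination of the propargylic alcohol delivers hydride to the proximal carbon C5 and aluminium to C4 within the five-membered aluminate, and iodinolysis with retention should give the Z-iodoalkene (C6 and I cis) that the ring alkene C4=C5 needs; C6 is untouched.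

Step 3
Reactants: 6 (2Z,4S,5E)-1-[(tert-butyldimethylsilyl)oxy]-2-iodohepta-2,5-dien-4-ol; 7 2-(bromomethyl)prop-2-enoic acid
Product: 8 (2Z,4S,5E)-1-[(tert-butyldimethylsilyl)oxy]-2-iodohepta-2,5-dien-4-yl 2-(bromomethyl)prop-2-enoate
Conditions: DCC, DMAP (5 mol %), CH2Cl2, 0 °C
Reagents that add atoms: none
Why: Steglich esterification under mild neutral conditions should acylate the doubly allylic alcohol without ionising it, the low DMAP loading and temperature limiting attack on the allylic bromide.

Step 4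
Reactants: 8 (2Z,4S,5E)-1-[(tert-butyldimethylsilyl)oxy]-2-iodohepta-2,5-dien-4-yl 2-(bromomethyl)prop-2-enoate
Product: 9 (5S)-3-(bromomethyl)-5-[(1Z)-3-[(tert-butyldimethylsilyl)oxy]-2-iodoprop-1-en-1-yl]furan-2(5H)-one
Conditions: second-generation Ru benzylidene catalyst (H2IMes)(PCy3)Cl2Ru=CHPh (5 mol %), CH2Cl2 (5 mM), 40 °C
Reagents that add atoms: none
Why: Ring-closing metathesis between the propenyl group and the 1,1-disubstituted acrylate should form the butenolide C7=C11 bond with loss of propene; the trisubstituted iodoalkene is too hindered and electron-poor to engage, and C6 is not involved.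

Step 5
Reactants: 10 4-(trimethylsilyl)but-3-yn-2-one
Product: 11 (3R)-3-methyl-1-(trimethylsilyl)hex-5-en-1-yn-3-ol
Conditions: allyldiisopropoxyborane, (S)-3,3'-Br2-BINOL (15 mol %), PhCF3/toluene, −35 °C
Reagents that add atoms: allyldiisopropoxyborane, C=CCB(OC(C)C)OC(C)C
Why: Chiral-diol-catalysed asymmetric allylboration of a ketone: exchange of an isopropoxy group for the BINOL gives a chiral allylboronate that adds through a closed chair transition state in which the silylalkynyl and methyl groups are differentiated, setting the C10 carbinol.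

Step 6
Reactants: 11 (3R)-3-methyl-1-(trimethylsilyl)hex-5-en-1-yn-3-ol
Product: 12 triethyl{[(3R)-3-methyl-1-(trimethylsilyl)hex-5-en-1-yn-3-yl]oxy}silane
Conditions: TESOTf, 2,6-lutidine, CH2Cl2, −78 → 0 °C
Reagents that add atoms: triethylsilyl trifluoromethanesulfonate, CC[Si](CC)(CC)OS(=O)(=O)C(F)(F)F
Why: Silylation of the hindered tertiary alcohol with a silyl triflate and a non-nucleophilic base is standard, and the TES ether suppresses retro-aldol and hemiacetal chemistry of the later β-oxy aldehyde.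

Step 7
Reactants: 12 triethyl{[(3R)-3-methyl-1-(trimethylsilyl)hex-5-en-1-yn-3-yl]oxy}silane
Product: 13 triethyl{[(3R)-3-methylhex-5-en-1-yn-3-yl]oxy}silane
Conditions: K2CO3 (cat.), MeOH, rt
Reagents that add atoms: none
Why: Base-catalysed methanolysis cleaves only the C(sp)–Si bond, the tertiary TES ether being stable to K2CO3/MeOH.

Step 8
Reactants: 13 triethyl{[(3R)-3-methylhex-5-en-1-yn-3-yl]oxy}silane
Product: 15 (3R)-3-methyl-3-[(triethylsilyl)oxy]pent-4-ynal, via ozonide 14 (not isolated)
Conditions: O3, CH2Cl2, −78 °C (Sudan III end point); then PPh3, −78 °C → rt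
Reagents that add atoms: ozone, [O-][O+]=O
Why: Ozonolysis is selective for the terminal alkene over the alkyne, and reductive cleavage of the ozonide should give the β-silyloxy aldehyde, which has no epimerisable centre.

Step 9
Reactants: 15 (3R)-3-methyl-3-[(triethylsilyl)oxy]pent-4-ynal
Product: 16 (3R,4E)-3-methyl-5-(tributylstannyl)-3-[(triethylsilyl)oxy]pent-4-enal
Conditions: Bu3SnH, PdCl2(PPh3)2 (3 mol %), THF, 0 °C
Reagents that add atoms: tributyltin hydride, CCCC[SnH](CCCC)CCCC
Why: Palladium-catalysed syn-hydrostannylation of the terminal alkyne, in which the fully substituted propargylic carbon steers tin to the terminal carbon, should give the E-alkenylstannane (the C1=C2 geometry); a saturated aldehyde is not reduced by Bu3SnH under these conditions.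

Step 10
Reactants: 9 (5S)-3-(bromomethyl)-5-[(1Z)-3-[(tert-butyldimethylsilyl)oxy]-2-iodoprop-1-en-1-yl]furan-2(5H)-one; 16 (3R,4E)-3-methyl-5-(tributylstannyl)-3-[(triethylsilyl)oxy]pent-4-enal
Product: 18 (4R,5S)-5-[(1Z)-3-[(tert-butyldimethylsilyl)oxy]-2-iodoprop-1-en-1-yl]-4-[(1S,3R,4E)-1-hydroxy-3-methyl-5-(tributylstannyl)-3-[(triethylsilyl)oxy]pent-4-en-1-yl]-3-methylideneoxolan-2-one, via allylzinc bromide 17 (not isolated)
Conditions: Zn dust (activated), THF/sat. aq. NH4Cl, 0 °C → rt
Reagents that add atoms: zinc, [Zn] (retained only in intermediate 17)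
Why: Barbier allylation: zinc inserts only into the allylic C–Br bond and the allylzinc adds through its γ-carbon C7 with allylic transposition, unveiling the exo-methylene lactone; attack anti to the C6 side chain should set C7 (trans-lactone) and a closed chair transition state with the aldehyde residue equatorial should set C8 as the 7,8-anti (8α) carbinol, the epimer that the next step needs.

Step 11
Reactants: 18 the 8α-carbinol from step 10; 19 (2R)-2-methylbutanoic acid
Product: 21 (1R,3R,4E)-1-{(2S,3R)-2-[(1Z)-3-[(tert-butyldimethylsilyl)oxy]-2-iodoprop-1-en-1-yl]-4-methylidene-5-oxooxolan-3-yl}-3-methyl-5-(tributylstannyl)-3-[(triethylsilyl)oxy]pent-4-en-1-yl (2R)-2-methylbutanoate, via alkoxyphosphonium carboxylate 20 (not isolated)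
Conditions: PPh3, DIAD, toluene, 0 °C → rt
Reagents that add atoms: triphenylphosphine, c1ccc(cc1)P(c1ccccc1)c1ccccc1 (retained only in intermediate 20)
Why: Mitsunobu esterification: the carboxylate of 19 displaces the oxyphosphonium group by SN2 with inversion, which should turn the 8α-alcohol into the 8β-ester of the target in the same step that installs the side chain; the acid stereocentre is not enolised.

Step 12
Reactants: 21 the iodo-stannane ester from step 11
Product: 23 the 10-O-triethylsilyl 15-O-tert-butyldimethylsilyl bis-ether of the target, via acylpalladium(II) iodide 22 (not isolated)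
Conditions: Pd2(dba)3·CHCl3 (10 mol %), AsPh3 (40 mol %), CO (3 atm), DMF, 50 °C, slow addition to 1 mM
Reagents that add atoms: carbon monoxide, [C-]#[O+]; palladium(0), [Pd], and triphenylarsine, c1ccc(cc1)[As](c1ccccc1)c1ccccc1 (both retained only in intermediate 22)
Why: Oxidative addition of Pd(0) into the C4–I bond with retention, CO insertion to the acylpalladium(II) iodide, intramolecular Sn→Pd transmetalation of the C2 alkenylstannane and reductive elimination should form the C3–C4 and C2–C3 bonds in one operation and deliver C3 at its final ketone oxidation level. The closest known reaction type is the intramolecular carbonylative Stille coupling of alkenyl iodides or triflates with alkenylstannanes that gives macrocyclic cross-conjugated divinyl ketones. The ten-membered carbocycle is closed by acyl–alkenyl reductive elimination from an eleven-membered palladacycle, that is a macrocyclisation at C2–C3 onto the preformed trans-fused lactone, and no other ring is formed. No stereocentre is created: C6, C7, C8 and C10 are spectators, and the 4Z and 1E geometries, fixed in steps 2 and 9, are carried through with retention. The step needs CO insertion to outrun direct coupling, ring closure to outrun oligomerisation, and the exo-methylene lactone to stay out of Heck-type insertion. These should be secured by the CO pressure (direct coupling would have to close a strained nine-membered diene), by high dilution with slow addition, by the weakly donating AsPh3 ligand that speeds transmetalation of the acyl complex, and by the cis relation of C6 and the acyl group across C4=C5, which turns the acylpalladium toward the stannane-bearing chain on C7.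

Step 13
Reactants: 23 the bis-silyl ether from step 12
Product: 24 (3aR,4R,6R,7E,10Z,11aR)-6-hydroxy-10-(hydroxymethyl)-6-methyl-3-methylidene-2,9-dioxo-2,3,3a,4,5,6,9,11a-octahydrocyclodeca[b]furan-4-yl (2R)-2-methylbutanoate
Conditions: HF·pyridine, pyridine/THF, 0 °C → rt
Reagents that add atoms: none
Why: Fluoride-mediated cleavage of the primary TBS and tertiary TES ethers under buffered, non-basic conditions should leave the dienone, the ester and the Michael-acceptor lactone intact.

**Compound list**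

1 | (E)-but-2-enal | C/C=C/C=O | starting material
2 | tert-butyldimethyl(prop-2-yn-1-yloxy)silane | C#CCO[Si](C)(C)C(C)(C)C | starting material
3 | methyl[3-(tert-butyldimethylsilyloxy)prop-1-yn-1-yl]zinc | C[Zn]C#CCO[Si](C)(C)C(C)(C)C | intermediate
4 | (4S,5E)-1-[(tert-butyldimethylsilyl)oxy]hept-5-en-2-yn-4-ol | O[C@@H](/C=C/C)C#CCO[Si](C)(C)C(C)(C)C | intermediate
5 | sodium salt of the cyclic alkenylaluminate of 4 (Al on C4 and on the C6 oxygen, two 2-methoxyethoxy ligands) | [Na+].COCCO[Al-]1(OCCOC)O[C@@H](/C=C/C)C=C1CO[Si](C)(C)C(C)(C)C | intermediate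
6 | (2Z,4S,5E)-1-[(tert-butyldimethylsilyl)oxy]-2-iodohepta-2,5-dien-4-ol | O[C@@H](/C=C/C)/C=C(I)/CO[Si](C)(C)C(C)(C)C | intermediate
7 | 2-(bromomethyl)prop-2-enoic acid | C=C(CBr)C(=O)O | starting material
8 | (2Z,4S,5E)-1-[(tert-butyldimethylsilyl)oxy]-2-iodohepta-2,5-dien-4-yl 2-(bromomethyl)prop-2-enoate | C=C(CBr)C(=O)O[C@@H](/C=C/C)/C=C(I)/CO[Si](C)(C)C(C)(C)C | intermediate
9 | (5S)-3-(bromomethyl)-5-[(1Z)-3-[(tert-butyldimethylsilyl)oxy]-2-iodoprop-1-en-1-yl]furan-2(5H)-one | BrCC1=C[C@@H](/C=C(I)/CO[Si](C)(C)C(C)(C)C)OC1=O | intermediate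
10 | 4-(trimethylsilyl)but-3-yn-2-one | CC(=O)C#C[Si](C)(C)C | starting material
11 | (3R)-3-methyl-1-(trimethylsilyl)hex-5-en-1-yn-3-ol | C[Si](C)(C)C#C[C@](C)(O)CC=C | intermediate
12 | triethyl{[(3R)-3-methyl-1-(trimethylsilyl)hex-5-en-1-yn-3-yl]oxy}silane | C[Si](C)(C)C#C[C@](C)(O[Si](CC)(CC)CC)CC=C | intermediate
13 | triethyl{[(3R)-3-methylhex-5-en-1-yn-3-yl]oxy}silane | C#C[C@](C)(O[Si](CC)(CC)CC)CC=C | intermediate
14 | 1,2,4-trioxolane (ozonide) of 13 | C#C[C@](C)(O[Si](CC)(CC)CC)CC1OCOO1 | intermediate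
15 | (3R)-3-methyl-3-[(triethylsilyl)oxy]pent-4-ynal | C#C[C@](C)(O[Si](CC)(CC)CC)CC=O | intermediate
16 | (3R,4E)-3-methyl-5-(tributylstannyl)-3-[(triethylsilyl)oxy]pent-4-enal | CCCC[Sn](CCCC)(CCCC)/C=C/[C@](C)(O[Si](CC)(CC)CC)CC=O | intermediate
17 | allylzinc bromide derived from 9 | Br[Zn]CC1=C[C@@H](/C=C(I)/CO[Si](C)(C)C(C)(C)C)OC1=O | intermediate
18 | (4R,5S)-5-[(1Z)-3-[(tert-butyldimethylsilyl)oxy]-2-iodoprop-1-en-1-yl]-4-[(1S,3R,4E)-1-hydroxy-3-methyl-5-(tributylstannyl)-3-[(triethylsilyl)oxy]pent-4-en-1-yl]-3-methylideneoxolan-2-one | C=C1C(=O)O[C@H](/C=C(I)/CO[Si](C)(C)C(C)(C)C)[C@H]1[C@@H](O)C[C@@](C)(O[Si](CC)(CC)CC)/C=C/[Sn](CCCC)(CCCC)CCCC | intermediate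
19 | (2R)-2-methylbutanoic acid | CC[C@@H](C)C(=O)O | starting material
20 | C8-oxytriphenylphosphonium (2R)-2-methylbutanoate of 18 | C=C1C(=O)O[C@H](/C=C(I)/CO[Si](C)(C)C(C)(C)C)[C@H]1[C@@H](O[P+](c2ccccc2)(c2ccccc2)c2ccccc2)C[C@@](C)(O[Si](CC)(CC)CC)/C=C/[Sn](CCCC)(CCCC)CCCC.CC[C@@H](C)C(=O)[O-] | intermediate
21 | (1R,3R,4E)-1-{(2S,3R)-2-[(1Z)-3-[(tert-butyldimethylsilyl)oxy]-2-iodoprop-1-en-1-yl]-4-methylidene-5-oxooxolan-3-yl}-3-methyl-5-(tributylstannyl)-3-[(triethylsilyl)oxy]pent-4-en-1-yl (2R)-2-methylbutanoate | C=C1C(=O)O[C@H](/C=C(I)/CO[Si](C)(C)C(C)(C)C)[C@H]1[C@H](OC(=O)[C@H](C)CC)C[C@@](C)(O[Si](CC)(CC)CC)/C=C/[Sn](CCCC)(CCCC)CCCC | intermediate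
22 | C3 acylpalladium(II) iodide bis(triphenylarsine) complex of 21 | C=C1C(=O)O[C@H](/C=C(/CO[Si](C)(C)C(C)(C)C)C(=O)[Pd](I)([As](c2ccccc2)(c2ccccc2)c2ccccc2)[As](c2ccccc2)(c2ccccc2)c2ccccc2)[C@H]1[C@H](OC(=O)[C@H](C)CC)C[C@@](C)(O[Si](CC)(CC)CC)/C=C/[Sn](CCCC)(CCCC)CCCC | intermediate
23 | (3aR,4R,6R,7E,10Z,11aR)-10-{[(tert-butyldimethylsilyl)oxy]methyl}-6-methyl-3-methylidene-2,9-dioxo-6-[(triethylsilyl)oxy]-2,3,3a,4,5,6,9,11a-octahydrocyclodeca[b]furan-4-yl (2R)-2-methylbutanoate | C=C1C(=O)O[C@@H]2/C=C(/CO[Si](C)(C)C(C)(C)C)C(=O)/C=C/[C@](C)(O[Si](CC)(CC)CC)C[C@@H](OC(=O)[C@H](C)CC)[C@@H]12 | intermediate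
24 | (3aR,4R,6R,7E,10Z,11aR)-6-hydroxy-10-(hydroxymethyl)-6-methyl-3-methylidene-2,9-dioxo-2,3,3a,4,5,6,9,11a-octahydrocyclodeca[b]furan-4-yl (2R)-2-methylbutanoate (CNP0232405.1) | C=C1C(=O)O[C@@H]2/C=C(/CO)C(=O)/C=C/[C@](C)(O)C[C@@H](OC(=O)[C@H](C)CC)[C@@H]12 | target

**Step count**

Total: 13 steps. Longest linear sequence: 9 steps (steps 5–13); the other branch (steps 1–4, then 10–13) is 8 steps.

**Steps most likely to fail, with fallbacks**

Step 12. The ring closure may lose to oligomerisation, to direct coupling without CO uptake, to protodestannylation, or to capture of the acylpalladium by the exo-methylene lactone. The fallback closes the same ring at C3–C4 by a Nozaki–Hiyama–Kishi addition to an enal and then oxidises; it sets out from 13 and returns at 23. Lithiation of 13 (n-BuLi, THF, −78 °C) and addition to paraformaldehyde would give propargylic alcohol F1, silylation (TESCl, imidazole) bis-silyl ether F2, and ozonolysis (O3, then PPh3) aldehyde F3. The zinc Barbier reaction of F3 with 9, run as in step 10, would give 8α-carbinol F4, and Mitsunobu esterification with 19, run as in step 11, ester F5. PPTS in MeOH/CH2Cl2 at 0 °C would free only the primary propargylic hydroxyl to give propargylic alcohol F6, and ruthenium-catalysed redox isomerisation (indenylbis(triphenylphosphine)ruthenium chloride, In(OTf)3, CSA, THF, 65 °C) would give E-enal F7. CrCl2 with catalytic NiCl2 in DMSO/THF at high dilution would add the C4 alkenylchromium to the C3 aldehyde to give macrocyclic dienol F8 as a mixture at C3, and DMP oxidation would give 23.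

Step 11. Displacement at the hindered C8 may be outrun by elimination toward C7 or by acyl transfer with retention. The fallback corrects C8 by oxidation and reagent-controlled reduction and then acylates with retention; it sets out from 18 and returns at 21. Buffered DMP oxidation (NaHCO3, CH2Cl2, 0 °C) would give C8 ketone F9. Corey–Bakshi–Shibata reduction (oxazaborolidine antipode matched to the required face, catecholborane, toluene, −78 °C) would give 8β-carbinol F10. Steglich acylation of F10 with 19 (DCC, DMAP, CH2Cl2, 0 °C) would give 21.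

Step 4. Ring closure onto the electron-poor 1,1-disubstituted alkene may be sluggish, the allylic bromide may degrade the catalyst, or the doubly allylic ester may ionise. The fallback closes the butenolide without the bromomethyl group and adds C13 afterwards; it sets out from 6 and returns at 9. Acryloyl chloride with iPr2NEt in CH2Cl2 at −78 °C would give acrylate F11, and ring-closing metathesis with the same ruthenium catalyst would give butenolide F12. A Morita–Baylis–Hillman reaction with aqueous formaldehyde (imidazole, THF/H2O, rt, kept short to protect C6) would give hydroxymethylbutenolide F13, and an Appel reaction (CBr4, PPh3, CH2Cl2, 0 °C) would give 9.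

**Further compounds**

F1 | step 12 | (4R)-4-methyl-4-[(triethylsilyl)oxy]hept-6-en-2-yn-1-ol | OCC#C[C@](C)(O[Si](CC)(CC)CC)CC=C
F2 | step 12 | (4R)-4-methyl-1,4-bis[(triethylsilyl)oxy]hept-6-en-2-yne | CC[Si](CC)(CC)OCC#C[C@](C)(O[Si](CC)(CC)CC)CC=C
F3 | step 12 | (3R)-3-methyl-3,6-bis[(triethylsilyl)oxy]hex-4-ynal | CC[Si](CC)(CC)OCC#C[C@](C)(O[Si](CC)(CC)CC)CC=O
F4 | step 12 | (4R,5S)-5-[(1Z)-3-[(tert-butyldimethylsilyl)oxy]-2-iodoprop-1-en-1-yl]-4-[(1S,3R)-1-hydroxy-3-methyl-3,6-bis[(triethylsilyl)oxy]hex-4-yn-1-yl]-3-methylideneoxolan-2-one | C=C1C(=O)O[C@H](/C=C(I)/CO[Si](C)(C)C(C)(C)C)[C@H]1[C@@H](O)C[C@@](C)(O[Si](CC)(CC)CC)C#CCO[Si](CC)(CC)CC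
F5 | step 12 | (1R,3R)-1-{(2S,3R)-2-[(1Z)-3-[(tert-butyldimethylsilyl)oxy]-2-iodoprop-1-en-1-yl]-4-methylidene-5-oxooxolan-3-yl}-3-methyl-3,6-bis[(triethylsilyl)oxy]hex-4-yn-1-yl (2R)-2-methylbutanoate | C=C1C(=O)O[C@H](/C=C(I)/CO[Si](C)(C)C(C)(C)C)[C@H]1[C@H](OC(=O)[C@H](C)CC)C[C@@](C)(O[Si](CC)(CC)CC)C#CCO[Si](CC)(CC)CC
F6 | step 12 | (1R,3R)-1-{(2S,3R)-2-[(1Z)-3-[(tert-butyldimethylsilyl)oxy]-2-iodoprop-1-en-1-yl]-4-methylidene-5-oxooxolan-3-yl}-6-hydroxy-3-methyl-3-[(triethylsilyl)oxy]hex-4-yn-1-yl (2R)-2-methylbutanoate | C=C1C(=O)O[C@H](/C=C(I)/CO[Si](C)(C)C(C)(C)C)[C@H]1[C@H](OC(=O)[C@H](C)CC)C[C@@](C)(O[Si](CC)(CC)CC)C#CCO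
F7 | step 12 | (1R,3R,4E)-1-{(2S,3R)-2-[(1Z)-3-[(tert-butyldimethylsilyl)oxy]-2-iodoprop-1-en-1-yl]-4-methylidene-5-oxooxolan-3-yl}-3-methyl-6-oxo-3-[(triethylsilyl)oxy]hex-4-en-1-yl (2R)-2-methylbutanoate | C=C1C(=O)O[C@H](/C=C(I)/CO[Si](C)(C)C(C)(C)C)[C@H]1[C@H](OC(=O)[C@H](C)CC)C[C@@](C)(O[Si](CC)(CC)CC)/C=C/C=O
F8 | step 12 | C3-hydroxy analogue of 23 (macrocyclic bis-allylic alcohol, both C3 epimers) | C=C1C(=O)O[C@@H]2/C=C(/CO[Si](C)(C)C(C)(C)C)C(O)/C=C/[C@](C)(O[Si](CC)(CC)CC)C[C@@H](OC(=O)[C@H](C)CC)[C@@H]12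
F9 | step 11 | C8 ketone of 18 | C=C1C(=O)O[C@H](/C=C(I)/CO[Si](C)(C)C(C)(C)C)[C@H]1C(=O)C[C@@](C)(O[Si](CC)(CC)CC)/C=C/[Sn](CCCC)(CCCC)CCCC
F10 | step 11 | C8 epimer of 18 (8β-carbinol, 1R in the side chain) | C=C1C(=O)O[C@H](/C=C(I)/CO[Si](C)(C)C(C)(C)C)[C@H]1[C@H](O)C[C@@](C)(O[Si](CC)(CC)CC)/C=C/[Sn](CCCC)(CCCC)CCCC
F11 | step 4 | (2Z,4S,5E)-1-[(tert-butyldimethylsilyl)oxy]-2-iodohepta-2,5-dien-4-yl prop-2-enoate | C=CC(=O)O[C@@H](/C=C/C)/C=C(I)/CO[Si](C)(C)C(C)(C)C
F12 | step 4 | (5S)-5-[(1Z)-3-[(tert-butyldimethylsilyl)oxy]-2-iodoprop-1-en-1-yl]furan-2(5H)-one | O=C1C=C[C@@H](/C=C(I)/CO[Si](C)(C)C(C)(C)C)O1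
F13 | step 4 | (5S)-5-[(1Z)-3-[(tert-butyldimethylsilyl)oxy]-2-iodoprop-1-en-1-yl]-3-(hydroxymethyl)furan-2(5H)-one | OCC1=C[C@@H](/C=C(I)/CO[Si](C)(C)C(C)(C)C)OC1=O
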